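The target is disconnected at the C3'–C3''' biaryl bond that joins ring B of the (2S)-flavanone half to ring B of the (2R,3R)-3-hydroxyflavanone half. Each of these two carbons is ortho to a phenolic oxygen (O4' and O4'''), so tying the two oxygens through one silicon atom makes the bond formation intramolecular and the ring formed only seven-membered. In one operation zerovalent nickel joins the two aryl iodides of the bridged, fully protected bis-flavonoid 15 and gives dibenzodioxasilepine 16, which enforces cross-coupling of two nearly identical halves without base. Both halves come from one resolved flavanone, 8; the second is made from it by C3 hydroxylation.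

Key step: step 11

Atom labels: unit 1 (flavanone) carries C2–C8a and C1'–C6'; unit 2 (3-hydroxyflavanone) carries C2''–C8a'' and C1'''–C6'''.

Remark: the (R,R) transfer-hydrogenation catalyst is assumed to reduce the (2R)-flavanone (4R carbinol as with simple aryl ketones, cis to the aryl group), leaving (2S)-7; the sense is to be confirmed on the first batch and the (S,S) catalyst taken if it is reversed.

Step 1
Reactants: 1 2,4,6-trihydroxyacetophenone
Product: 2 1-[2,4-bis(benzyloxy)-6-hydroxyphenyl]ethan-1-one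
Conditions: BnBr (2.1 equiv), K2CO3, DMF, 0 °C → rt
Reagents that add atoms: benzyl bromide, BrCc1ccccc1
Why: Williamson etherification; the hydroxyl that is hydrogen-bonded to the acetyl carbonyl is the least nucleophilic and should stay free.

Step 2
Reactants: 3 4-hydroxy-3-iodobenzaldehyde
Product: 4 3-iodo-4-(methoxymethoxy)benzaldehyde
Conditions: MOMCl, K2CO3, acetone, 0 °C → rt
Reagents that add atoms: chloromethyl methyl ether, COCCl
Why: O-alkylation of the acidic ortho-iodophenol to a base-stable acetal, so that the aldehyde is not deactivated as a phenoxide in the condensation that follows.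

Step 3
Reactants: 2 1-[2,4-bis(benzyloxy)-6-hydroxyphenyl]ethan-1-one; 4 3-iodo-4-(methoxymethoxy)benzaldehyde
Product: 5 (2E)-1-[2,4-bis(benzyloxy)-6-hydroxyphenyl]-3-[3-iodo-4-(methoxymethoxy)phenyl]prop-2-en-1-one
Conditions: KOH (50% aq.), EtOH, rt; then dilute HCl to pH 5
Reagents that add atoms: none
Why: Claisen–Schmidt condensation of a methyl ketone with a non-enolisable aldehyde; elimination from the aldol gives the E-enone, and benzyl ethers, the acetal and the aryl iodide tolerate hydroxide at room temperature.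

Step 4
Reactants: 5 (2E)-2'-hydroxychalcone
Product: 6 rac-5,7-bis(benzyloxy)-2-[3-iodo-4-(methoxymethoxy)phenyl]chroman-4-one
Conditions: NaOAc, EtOH, reflux
Reagents that add atoms: none
Why: Base-mediated intramolecular oxa-Michael addition (6-endo-trig) of the 2'-phenol to the enone; the 6'-benzyloxy group twists the chalcone and shifts the equilibrium to the flavanone, which forms as the racemate.

Step 5
Reactants: 6 rac-5,7-bis(benzyloxy)-2-[3-iodo-4-(methoxymethoxy)phenyl]chroman-4-one
Product: 7 (2S)-5,7-bis(benzyloxy)-2-[3-iodo-4-(methoxymethoxy)phenyl]chroman-4-one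
Conditions: RhCl[(R,R)-TsDPEN](C5Me5) (1 mol%), HCO2H/Et3N (5:2), EtOAc, rt to 40 °C, stopped just past half conversion
Reagents that add atoms: none
Why: Kinetic resolution by Noyori-type asymmetric transfer hydrogenation; the catalyst should reduce the (2R)-ketone to the cis-(2R,4R)-flavan-4-ol much faster than its enantiomer, so C2 of 7 is selected (not created) and the unreacted (2S)-ketone is separated from the alcohol by chromatography.

Step 6
Reactants: 7 (2S)-5,7-bis(benzyloxy)-2-[3-iodo-4-(methoxymethoxy)phenyl]chroman-4-one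
Product: 8 (2S)-5,7-bis(benzyloxy)-2-(4-hydroxy-3-iodophenyl)chroman-4-one
Conditions: 3 M HCl, MeOH/THF, 45 °C
Reagents that add atoms: none
Why: Acid-catalysed cleavage of the aryl methoxymethyl acetal; benzyl ethers and the aryl iodide are inert, and the flavanone, which is labile only to base, should keep its C2 configuration.

Step 7
Reactants: 8 (2S)-5,7-bis(benzyloxy)-2-(4-hydroxy-3-iodophenyl)chroman-4-one
Product: 9 (2S)-5,7-bis(benzyloxy)-4-[(tert-butyldimethylsilyl)oxy]-2-{4-[(tert-butyldimethylsilyl)oxy]-3-iodophenyl}-2H-chromene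
Conditions: TBSOTf (2.5 equiv), Et3N (4 equiv), CH2Cl2, −78 → 0 °C
Reagents that add atoms: tert-butyldimethylsilyl trifluoromethanesulfonate, CC(C)(C)[Si](C)(C)OS(=O)(=O)C(F)(F)F
Why: Phenol silylation together with soft enolisation (silyl triflate activates the ketone, Et3N removes H3) gives the silyl enol ether without a free enolate, so the retro-oxa-Michael ring opening that would scramble C2 has no pathway.

Step 8
Reactants: 9 (2S)-4-silyloxy-2H-chromene
Product: 11 (2R,3R)-5,7-bis(benzyloxy)-3-[(tert-butyldimethylsilyl)oxy]-2-{4-[(tert-butyldimethylsilyl)oxy]-3-iodophenyl}chroman-4-one, via siloxy epoxide 10 (not isolated)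
Conditions: mCPBA (1.05 equiv), CH2Cl2, −20 → 0 °C
Reagents that add atoms: 3-chloroperbenzoic acid, O=C(OO)c1cccc(Cl)c1
Why: Rubottom oxidation; the peracid should epoxidise the enol ether on the face anti to the C2 aryl group (as electrophiles add to flav-3-enes), the siloxy oxirane opens to the C4 cation stabilised by the 5,7-dialkoxy ring A, and a 1,4 oxygen-to-oxygen silyl shift gives the 2,3-trans α-silyloxy ketone, C2 being untouched (its descriptor changes from S to R only because O3 raises the priority of C3).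

Step 9
Reactants: 11 (2R,3R)-bis-silyl ether
Product: 12 (2R,3R)-5,7-bis(benzyloxy)-3-[(tert-butyldimethylsilyl)oxy]-2-(4-hydroxy-3-iodophenyl)chroman-4-one
Conditions: KHF2 (2.5 equiv), MeOH/THF, rt
Reagents that add atoms: none
Why: Selective fluoride-mediated desilylation; the aryl silyl ether (phenoxide leaving group, helped by the ortho iodine) is cleaved while the secondary alkyl silyl ether at O3 stays, and the weakly acidic medium should not epimerise C2 or C3.

Step 10
Reactants: 8 (2S)-5,7-bis(benzyloxy)-2-(4-hydroxy-3-iodophenyl)chroman-4-one; 13 dichlorodiisopropylsilane; 12 (2R,3R)-5,7-bis(benzyloxy)-3-[(tert-butyldimethylsilyl)oxy]-2-(4-hydroxy-3-iodophenyl)chroman-4-one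
Product: 15 diisopropylsilylene-bridged bis(aryl iodide) of the two protected halves, via aryloxychlorosilane 14 (not isolated)
Conditions: 8 added slowly to i-Pr2SiCl2 (4 equiv), imidazole, CH2Cl2, 0 °C; excess silane removed under high vacuum; then 12 (1.0 equiv), imidazole, DMF, 0 °C → rt; chromatography on Et3N-deactivated silica
Reagents that add atoms: none
Why: Two successive substitutions at silicon (silyl ether formation); the first phenol meets a large excess of dichlorosilane so that only one chloride is displaced, the volatile excess is removed, and the only free hydroxyl of 12 takes the second position, imidazole being too weak a base to open either flavanone ring.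

Step 11
Reactants: 15 diisopropylsilylene-bridged bis(aryl iodide)
Product: 16 6,6-diisopropyldibenzo[d,f][1,3,2]dioxasilepine carrying the protected flavanone at C2 and the protected 3-silyloxyflavanone at C10
Conditions: Ni(cod)2 (2.5 equiv), PPh3 (5 equiv), degassed DMF, 50 °C, slow addition of 15 (final 0.005 M)
Reagents that add atoms: none
Why: One C–I bond adds oxidatively to zerovalent nickel to give an arylnickel iodide of divalent nickel, the tethered second C–I bond is then activated at the same metal (directly or through a monovalent/trivalent nickel relay), and reductive elimination from the resulting diarylnickel species, an eight-membered nickelacycle, forms C3'–C3''' and expels NiI2. The closest known reaction type is the tether-directed intramolecular Ullmann-type reductive coupling of bis(2-haloaryl) ethers and esters to unsymmetrical 2,2'-biphenols, run here with stoichiometric zerovalent nickel and applied to a silylene tether. The ring closed is the seven-membered 1,3-dioxa-2-silepine ring (C3'–C4'–O–Si–O–C4'''–C3'''), formed by ring contraction of the nickelacycle in the reductive elimination, with the two isopropyl groups on silicon favouring the folded conformer. No stereocenter is created, and the new axis, flanked by only two ortho oxygens, needs no control. The selectivity required is cross- over homo-coupling and bond formation at C3' and C3''' only; both follow from the O4'–Si–O4''' bridge and from the iodine atoms placed ortho to these oxygens in 3, while high dilution holds back intermolecular coupling. The medium is aprotic and free of base and boron, so the base-labile C2, C2'' and C3'' centers, the ketones and the aryl–O–Si bonds are expected to persist.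

Step 12
Reactants: 16 silylene-bridged protected biflavonoid
Product: 17 5,7,5'',7''-tetra-O-benzyl ether of the target
Conditions: HF·pyridine (excess), THF, 0 → 25 °C
Reagents that add atoms: none
Why: Fluoride-driven Si–O cleavage under weakly acidic conditions removes the silylene bridge and the O3'' silyl ether, while benzyl ethers and the acid-stable flavanone centers are untouched.

Step 13
Reactants: 17 5,7,5'',7''-tetra-O-benzyl ether of the target
Product: 18 CNP0201582.1
Conditions: H2 (1 bar), 10% Pd/C, EtOAc/MeOH, rt, stopped at complete debenzylation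
Reagents that add atoms: none
Why: Catalytic hydrogenolysis of the four benzyl aryl ethers; no aryl halide remains, and the ketones and the C2–O1 bonds of flavanones survive short exposure at room temperature and low pressure.

Compound list
1 | 2,4,6-trihydroxyacetophenone | CC(=O)c1c(O)cc(O)cc1O | starting material
2 | 1-[2,4-bis(benzyloxy)-6-hydroxyphenyl]ethan-1-one | CC(=O)c1c(O)cc(OCc2ccccc2)cc1OCc1ccccc1 | intermediate
3 | 4-hydroxy-3-iodobenzaldehyde | O=Cc1ccc(O)c(I)c1 | starting material
4 | 3-iodo-4-(methoxymethoxy)benzaldehyde | COCOc1ccc(C=O)cc1I | intermediate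
5 | (2E)-1-[2,4-bis(benzyloxy)-6-hydroxyphenyl]-3-[3-iodo-4-(methoxymethoxy)phenyl]prop-2-en-1-one | COCOc1ccc(/C=C/C(=O)c2c(O)cc(OCc3ccccc3)cc2OCc2ccccc2)cc1I | intermediate
6 | rac-5,7-bis(benzyloxy)-2-[3-iodo-4-(methoxymethoxy)phenyl]-2,3-dihydro-4H-chromen-4-one (racemate) | O=C1CC(c2ccc(OCOC)c(I)c2)Oc2cc(OCc3ccccc3)cc(OCc3ccccc3)c21 | intermediate
7 | (2S)-5,7-bis(benzyloxy)-2-[3-iodo-4-(methoxymethoxy)phenyl]-2,3-dihydro-4H-chromen-4-one | O=C1C[C@@H](c2ccc(OCOC)c(I)c2)Oc2cc(OCc3ccccc3)cc(OCc3ccccc3)c21 | intermediate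
8 | (2S)-5,7-bis(benzyloxy)-2-(4-hydroxy-3-iodophenyl)-2,3-dihydro-4H-chromen-4-one (protected unit 1) | O=C1C[C@@H](c2ccc(O)c(I)c2)Oc2cc(OCc3ccccc3)cc(OCc3ccccc3)c21 | intermediate
9 | (2S)-5,7-bis(benzyloxy)-4-[(tert-butyldimethylsilyl)oxy]-2-{4-[(tert-butyldimethylsilyl)oxy]-3-iodophenyl}-2H-chromene | CC(C)(C)[Si](C)(C)OC1=C[C@@H](c2ccc(O[Si](C)(C)C(C)(C)C)c(I)c2)Oc2cc(OCc3ccccc3)cc(OCc3ccccc3)c21 | intermediate
10 | 3,4-epoxide of 9, oxirane oxygen anti to the C2 aryl group, silyloxy group on C4 | CC(C)(C)[Si](C)(C)O[C@@]12O[C@@H]1[C@@H](c1ccc(O[Si](C)(C)C(C)(C)C)c(I)c1)Oc1cc(OCc3ccccc3)cc(OCc3ccccc3)c12 | intermediate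
11 | (2R,3R)-5,7-bis(benzyloxy)-3-[(tert-butyldimethylsilyl)oxy]-2-{4-[(tert-butyldimethylsilyl)oxy]-3-iodophenyl}-2,3-dihydro-4H-chromen-4-one | CC(C)(C)[Si](C)(C)Oc1ccc([C@H]2Oc3cc(OCc4ccccc4)cc(OCc4ccccc4)c3C(=O)[C@@H]2O[Si](C)(C)C(C)(C)C)cc1I | intermediate
12 | (2R,3R)-5,7-bis(benzyloxy)-3-[(tert-butyldimethylsilyl)oxy]-2-(4-hydroxy-3-iodophenyl)-2,3-dihydro-4H-chromen-4-one (protected unit 2) | Oc1ccc([C@H]2Oc3cc(OCc4ccccc4)cc(OCc4ccccc4)c3C(=O)[C@@H]2O[Si](C)(C)C(C)(C)C)cc1I | intermediate
13 | dichlorodiisopropylsilane | CC(C)[Si](Cl)(Cl)C(C)C | starting material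
14 | (2S)-5,7-bis(benzyloxy)-2-(4-{[chloro(diisopropyl)silyl]oxy}-3-iodophenyl)-2,3-dihydro-4H-chromen-4-one | O=C1C[C@@H](c2ccc(O[Si](Cl)(C(C)C)C(C)C)c(I)c2)Oc2cc(OCc3ccccc3)cc(OCc3ccccc3)c21 | intermediate
15 | {4-[(2S)-5,7-bis(benzyloxy)-4-oxochroman-2-yl]-2-iodophenoxy}{4-[(2R,3R)-5,7-bis(benzyloxy)-3-[(tert-butyldimethylsilyl)oxy]-4-oxochroman-2-yl]-2-iodophenoxy}diisopropylsilane | O=C1C[C@@H](c2ccc(O[Si](C(C)C)(C(C)C)Oc3ccc([C@H]4Oc5cc(OCc6ccccc6)cc(OCc6ccccc6)c5C(=O)[C@@H]4O[Si](C)(C)C(C)(C)C)cc3I)c(I)c2)Oc2cc(OCc3ccccc3)cc(OCc3ccccc3)c21 | intermediate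
16 | 6,6-diisopropyldibenzo[d,f][1,3,2]dioxasilepine bearing (2S)-5,7-bis(benzyloxy)-4-oxochroman-2-yl at C2 and (2R,3R)-5,7-bis(benzyloxy)-3-[(tert-butyldimethylsilyl)oxy]-4-oxochroman-2-yl at C10 | O=C1C[C@@H](c2ccc3O[Si](C(C)C)(C(C)C)Oc4ccc([C@H]5Oc6cc(OCc7ccccc7)cc(OCc7ccccc7)c6C(=O)[C@@H]5O[Si](C)(C)C(C)(C)C)cc4-c3c2)Oc2cc(OCc3ccccc3)cc(OCc3ccccc3)c21 | intermediate
17 | (2R,3R)-5,7-bis(benzyloxy)-2-{5'-[(2S)-5,7-bis(benzyloxy)-4-oxochroman-2-yl]-2',6-dihydroxy-[1,1'-biphenyl]-3-yl}-3-hydroxy-2,3-dihydro-4H-chromen-4-one | O=C1C[C@@H](c2ccc(O)c(-c3cc([C@H]4Oc5cc(OCc6ccccc6)cc(OCc6ccccc6)c5C(=O)[C@@H]4O)ccc3O)c2)Oc2cc(OCc3ccccc3)cc(OCc3ccccc3)c21 | intermediate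
18 | CNP0201582.1, (2R,3R)-2-{2',6-dihydroxy-5'-[(2S)-5,7-dihydroxy-4-oxo-3,4-dihydro-2H-chromen-2-yl]-[1,1'-biphenyl]-3-yl}-3,5,7-trihydroxy-2,3-dihydro-4H-chromen-4-one | O=C1C[C@@H](c2ccc(O)c(-c3cc([C@H]4Oc5cc(O)cc(O)c5C(=O)[C@@H]4O)ccc3O)c2)Oc2cc(O)cc(O)c21 | target

Total steps: 13. Longest linear sequence: 12 steps (steps 1 and 3 to 13, from 1 to 18).

Steps most likely to fail

Step 11. Ring closure may be outrun by reductive loss of iodine from the arylnickel intermediate or by intermolecular coupling to oligomers, and traces of water may cleave the aryl–O–Si bridge before the second C–I bond is engaged. The fallback gives up the tether and makes the same bond by an intermolecular cross-coupling in which the two halves differ in function; it sets out from 8 and 11 and comes back at 17. Phenol 8 is silylated (TBSCl, imidazole, DMF) to (2S)-5,7-bis(benzyloxy)-2-{4-[(tert-butyldimethylsilyl)oxy]-3-iodophenyl}chroman-4-one F1. Miyaura borylation (B2pin2, PdCl2(dppf), KOAc, dioxane, 80 °C) converts it into the pinacol boronate F2. Suzuki–Miyaura coupling of F2 with iodide 11 (Pd(OAc)2, SPhos, K3PO4, toluene/water, 40 °C, short reaction time to spare the flavanone center) gives the open tris(tert-butyldimethylsilyl) ether of the biaryl F3. HF·pyridine in THF then removes the three silyl groups and delivers 17.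

Step 8 (with step 7). Configuration at C2 may erode during enol ether formation, the peracid may attack the face syn to the aryl group, or the silyl group may be lost by hydrolysis instead of migrating. The fallback builds the 3-hydroxyflavanone from an open-chain epoxide; it sets out from 2 and 4 and comes back at 11. Ketone 2 is protected (MOMCl, NaH, DMF, 0 °C) as 1-[2,4-bis(benzyloxy)-6-(methoxymethoxy)phenyl]ethan-1-one F4. Claisen–Schmidt condensation with 4 (KOH, EtOH) gives the 2'-O-protected (E)-chalcone F5. Juliá–Colonna epoxidation (poly-L-leucine, urea–hydrogen peroxide, DBU, THF) gives the (2R,3S)-epoxy ketone F6. HCl in MeOH/THF removes both acetals, and the freed 2'-phenol opens the oxirane at the benzylic carbon with inversion (6-endo) to give (2R,3R)-5,7-bis(benzyloxy)-3-hydroxy-2-(4-hydroxy-3-iodophenyl)chroman-4-one F7. TBSOTf and 2,6-lutidine in CH2Cl2 silylate both hydroxyls and give 11.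

Step 5. The ketone, flanked by the 5-benzyloxy group and deactivated by two alkoxy donors, may accept hydride so slowly that the two enantiomers are not told apart well enough. The fallback replaces the catalytic resolution by a physical one; it sets out from 6 and comes back at 7. Racemic 6 is separated by preparative chromatography on a chiral stationary phase (amylose tris(3,5-dimethylphenylcarbamate), heptane/2-propanol); the unwanted (2R) enantiomer is racemised under the conditions of step 4 (NaOAc, EtOH, reflux) and recycled. No compound outside the list is made (F0).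

Further compounds
F1 | step 11 | (2S)-5,7-bis(benzyloxy)-2-{4-[(tert-butyldimethylsilyl)oxy]-3-iodophenyl}-2,3-dihydro-4H-chromen-4-one | O=C1C[C@@H](c2ccc(O[Si](C)(C)C(C)(C)C)c(I)c2)Oc2cc(OCc3ccccc3)cc(OCc3ccccc3)c21
F2 | step 11 | (2S)-5,7-bis(benzyloxy)-2-{4-[(tert-butyldimethylsilyl)oxy]-3-(4,4,5,5-tetramethyl-1,3,2-dioxaborolan-2-yl)phenyl}-2,3-dihydro-4H-chromen-4-one | O=C1C[C@@H](c2ccc(O[Si](C)(C)C(C)(C)C)c(B3OC(C)(C)C(C)(C)O3)c2)Oc2cc(OCc3ccccc3)cc(OCc3ccccc3)c21
F3 | step 11 | 4',4''',3''-tris-O-(tert-butyldimethylsilyl) ether of 17 | O=C1C[C@@H](c2ccc(O[Si](C)(C)C(C)(C)C)c(-c3cc([C@H]4Oc5cc(OCc6ccccc6)cc(OCc6ccccc6)c5C(=O)[C@@H]4O[Si](C)(C)C(C)(C)C)ccc3O[Si](C)(C)C(C)(C)C)c2)Oc2cc(OCc3ccccc3)cc(OCc3ccccc3)c21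
F4 | step 8 | 1-[2,4-bis(benzyloxy)-6-(methoxymethoxy)phenyl]ethan-1-one | CC(=O)c1c(OCOC)cc(OCc2ccccc2)cc1OCc1ccccc1
F5 | step 8 | (2E)-1-[2,4-bis(benzyloxy)-6-(methoxymethoxy)phenyl]-3-[3-iodo-4-(methoxymethoxy)phenyl]prop-2-en-1-one | COCOc1ccc(/C=C/C(=O)c2c(OCOC)cc(OCc3ccccc3)cc2OCc2ccccc2)cc1I
F6 | step 8 | [2,4-bis(benzyloxy)-6-(methoxymethoxy)phenyl]{(2R,3S)-3-[3-iodo-4-(methoxymethoxy)phenyl]oxiran-2-yl}methanone | O=C(c1c(OCOC)cc(OCc2ccccc2)cc1OCc1ccccc1)[C@@H]1O[C@H]1c1ccc(OCOC)c(I)c1
F7 | step 8 | (2R,3R)-5,7-bis(benzyloxy)-3-hydroxy-2-(4-hydroxy-3-iodophenyl)-2,3-dihydro-4H-chromen-4-one | Oc1ccc([C@H]2Oc3cc(OCc4ccccc4)cc(OCc4ccccc4)c3C(=O)[C@@H]2O)cc1I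
F0 | step 5 | none | none
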